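**Plan**

1. Numbering used throughout: cyclobutane C1 (CO2Me), C2 (CO2H), C3 (next to C2) and C4 (next to C1), each of C3/C4 carrying CH3 and a 4-methoxy-3-methyl-2-oxo-2H-pyran-6-yl ring. Enabling feature: C1 and C2 differ only as ester versus acid, so with both arms as CH2OH the ring is meso (mirror plane through the midpoints of C1–C2 and C3–C4), and the two cis arms can share a five-membered lactone ring.
2. Cuts, in order: the C2 carboxyl back to CH2OH and the C1 ester back to the lactone C1–C(=O)–O–CH2–C2; the lactone back to the meso diol; each pyranone at O1–C2 and C5–C6; the cyclobutane at C1–C4 and C2–C3.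
3. Forward: a [2+2] builds the cyclobutane (with temporary anhydride and dioxepane rings), the anhydride carbons are grown into the two pyranone rings, the acetonide is removed, and the γ-lactone ring is closed enzymatically and reopened at the end.
4. Stereochemistry: the relative configuration of C1–C4 comes from the cis-anti-cis photocycloaddition; the absolute configuration comes from the dehydrogenase choosing one of two enantiotopic CH2OH groups.
5. Assumption: the enzyme keeps the sense it shows with unsubstituted meso cis-1,2-bis(hydroxymethyl)cycloalkanes, which here corresponds to oxidation of the C1 arm.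

Key step: step 7

**Route**

Step 1
Reactants: 1 2,3-dimethylmaleic anhydride; 2 4,7-dihydro-2,2-dimethyl-1,3-dioxepine
Product: 3 meso cis-anti-cis photoadduct (C1/C2 bridged by CH2–O–C(CH3)2–O–CH2, C3/C4 each bearing CH3 and bridged by the anhydride; CH2O and CH3 groups on one face, anhydride carbonyls on the other)
Conditions: hν (350 nm), benzophenone (0.2 equiv), 2 (4 equiv), MeCN, rt
Reagents that add atoms: none
Why: Triplet-sensitised [2+2] photocycloaddition through a 1,4-biradical, in which the five- and seven-membered rings hold both ring fusions cis and approach of the anhydride anti to the dioxepine CH2O groups should give the cis-anti-cis adduct, fixing the relative configuration of C1–C4.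

Step 2
Reactants: 3 photoadduct anhydride
Product: 5 dimethyl diester (C3 and C4 each CH3 and CO2Me; acetonide retained), via sodium half-ester carboxylate 4 (not isolated)
Conditions: NaOMe (1.1 equiv), MeOH, rt; evaporate; MeI (3 equiv), DMF, rt
Reagents that add atoms: sodium methoxide, [Na+].[O-]C; iodomethane, CI
Why: Methoxide opens the tetrasubstituted succinic anhydride and the resulting carboxylate is esterified by SN2 alkylation with MeI, basic conditions that leave the acetonide and all four stereocentres untouched.

Step 3
Reactants: 5 dimethyl diester; 6 ethyl 2-methylacetoacetate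
Product: 7 bis(3,5-dioxo ester) (each CO2Me replaced by C(=O)CH2C(=O)CH(CH3)CO2Et; CH(CH3) centres unassigned, partly enolised)
Conditions: 6 (6 equiv), LiN(iPr)2 (12 equiv), THF, −78 to 0 °C; then 5, 0 °C to rt; AcOH quench
Reagents that add atoms: none
Why: Two-directional crossed Claisen condensation in which the terminal carbanion of the β-keto ester dianion attacks each methyl ester and methoxide leaves, the product resting as an unreactive polyenolate until the quench; the esters sit on quaternary carbons, hence the excess of dianion and the warming.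

Step 4
Reactants: 7 bis(3,5-dioxo ester)
Product: 8 bis(4-hydroxy-3-methyl-2-oxo-2H-pyran-6-yl) acetonide
Conditions: DBU (3 equiv), toluene, 80 °C; citric acid work-up
Reagents that add atoms: none
Why: Base-mediated lactonisation (6-exo-trig attack of the C5 enolate oxygen on the ethyl ester with loss of ethoxide) is the standard closure of 3,5-dioxo esters to 4-hydroxy-2-pyranones and removes the unassigned CH(CH3) centres.

Step 5
Reactants: 8 bis(4-hydroxypyranone)
Product: 9 bis(4-methoxy-3-methyl-2-oxo-2H-pyran-6-yl) acetonide
Conditions: Me2SO4 (3 equiv), K2CO3 (4 equiv), acetone, reflux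
Reagents that add atoms: dimethyl sulfate, COS(=O)(=O)OC
Why: O-methylation of the vinylogous acid with a hard electrophile under carbonate is the usual entry to 4-methoxy-3-methyl-2-pyranones, the 2-pyranone being favoured over the 2-methoxy-4-pyranone isomer when C5 is unsubstituted.

Step 6
Reactants: 9 bis(methoxypyranone) acetonide
Product: 10 meso diol (cis-1,2-bis(hydroxymethyl) groups cis to both CH3 and trans to both pyranonyl groups)
Conditions: AcOH/H2O/THF (3:1:1), 40 °C
Reagents that add atoms: none
Why: Acid-catalysed acetal hydrolysis of the seven-membered acetonide, which is far more labile than the vinylogous ester methoxy groups, exposes the two enantiotopic CH2OH groups.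

Step 7
Reactants: 10 meso diol
Product: 13 cis-fused γ-lactone (carbonyl on C1, OCH2 on C2), via hydroxy aldehyde 11 (not isolated), via lactol 12 (not isolated)
Conditions: horse liver alcohol dehydrogenase, NAD+ (5 mol %), FMN (2.2 equiv), 0.1 M glycine–NaOH buffer pH 9, DMSO (10 vol %), 25 °C
Reagents that add atoms: none
Why: In the enzyme–NAD+ complex one CH2OH binds to the active-site zinc as its alkoxide and transfers hydride to C4 of the nicotinamide to give hydroxy aldehyde 11, whose cis CH2OH adds to the formyl group to give lactol 12; a second hydride transfer from the lactol C–H gives lactone 13, and NADH is reoxidised by FMN. The closest known reaction type is the horse liver alcohol dehydrogenase oxidation of meso cis-1,2-bis(hydroxymethyl)cycloalkanes, the cyclobutane member included, to enantioenriched cis-fused lactones. The one ring closed is the γ-lactone (a 3-oxabicyclo[3.2.0]heptan-2-one), formed by 5-exo-trig hemiacetalisation and made permanent by the second oxidation. No stereocentre is created; the step makes C1 and C2 different and so fixes the absolute configuration of the four existing centres. The selectivity needed is between the two enantiotopic CH2OH groups and comes from the chiral active site alone, while the substrate supplies the mirror plane through the midpoints of C1–C2 and C3–C4, the cis arrangement that makes lactol closure faster than further oxidation of the free aldehyde, and the placement of both arms on the face away from the pyranones. The lactone is not a substrate, so over-oxidation to the meso diacid is not expected.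

Step 8
Reactants: 13 γ-lactone
Product: 15 hydroxy methyl ester (CO2Me on C1, CH2OH on C2), via potassium hydroxy carboxylate 14 (not isolated)
Conditions: KOH (1.05 equiv), THF/H2O, 0 °C; freeze-dry; MeI (5 equiv), DMF, 0 °C to rt; used crude
Reagents that add atoms: potassium hydroxide, [K+].[OH-]; iodomethane, CI
Why: Saponification of the strained cis-fused γ-lactone with one equivalent of hydroxide (acyl–oxygen cleavage, the vinylogous-carbonate pyranone carbonyls being much less electrophilic) followed by SN2 methylation of the dry carboxylate in DMF gives the hydroxy ester without acid or alkoxide that would re-close the lactone or epimerise C1.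

Step 9
Reactants: 15 hydroxy methyl ester
Product: 16 target acid ester
Conditions: TEMPO (0.2 equiv), PhI(OAc)2 (2.5 equiv), MeCN/H2O (1:1), rt
Reagents that add atoms: water, O
Why: Oxoammonium (TEMPO/PhI(OAc)2) oxidation of the primary alcohol through the aldehyde hydrate to the carboxylic acid runs near neutrality, which should spare the methyl ester, the pyranones and the C1/C2 configuration.

**Compound list**

1 | 2,3-dimethylmaleic anhydride | CC1=C(C)C(=O)OC1=O | starting material
2 | 4,7-dihydro-2,2-dimethyl-1,3-dioxepine | CC1(C)OC/C=C\CO1 | starting material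
3 | meso cis-anti-cis photoadduct (dioxepane-fused 3,4-dimethylcyclobutane-3,4-dicarboxylic anhydride; CH2O and CH3 on one face, anhydride on the other) | CC1(C)OC[C@@H]2[C@H](CO1)[C@@]3(C)C(=O)OC(=O)[C@@]23C | intermediate
4 | sodium salt of the half methyl ester of 3 (racemic, one enantiomer drawn) | CC1(C)OC[C@@H]2[C@H](CO1)[C@@](C)(C(=O)OC)[C@@]2(C)C(=O)[O-].[Na+] | intermediate (not isolated)
5 | meso dimethyl diester (C3, C4: CH3 and CO2Me; C1, C2: acetonide-bridged CH2O) | CC1(C)OC[C@@H]2[C@H](CO1)[C@@](C)(C(=O)OC)[C@@]2(C)C(=O)OC | intermediate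
6 | ethyl 2-methylacetoacetate | CCOC(=O)C(C)C(C)=O | starting material
7 | bis(3,5-dioxo ester) (C3, C4: CH3 and C(=O)CH2C(=O)CH(CH3)CO2Et; side-chain CH(CH3) unassigned) | CC1(C)OC[C@@H]2[C@H](CO1)[C@@](C)(C(=O)CC(=O)C(C)C(=O)OCC)[C@@]2(C)C(=O)CC(=O)C(C)C(=O)OCC | intermediate
8 | meso bis(4-hydroxy-3-methyl-2-oxo-2H-pyran-6-yl) acetonide | CC1(C)OC[C@@H]2[C@H](CO1)[C@@](C)(c3cc(O)c(C)c(=O)o3)[C@@]2(C)c4cc(O)c(C)c(=O)o4 | intermediate
9 | meso bis(4-methoxy-3-methyl-2-oxo-2H-pyran-6-yl) acetonide | CC1(C)OC[C@@H]2[C@H](CO1)[C@@](C)(c3cc(OC)c(C)c(=O)o3)[C@@]2(C)c4cc(OC)c(C)c(=O)o4 | intermediate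
10 | meso cis-1,2-bis(hydroxymethyl)-3,4-dimethyl-3,4-bis(4-methoxy-3-methyl-2-oxo-2H-pyran-6-yl)cyclobutane (CH2OH cis to CH3, trans to pyranonyl) | OC[C@@H]1[C@H](CO)[C@@](C)(c2cc(OC)c(C)c(=O)o2)[C@@]1(C)c3cc(OC)c(C)c(=O)o3 | intermediate
11 | hydroxy aldehyde (CHO on C1, CH2OH on C2) | O=C[C@@H]1[C@H](CO)[C@@](C)(c2cc(OC)c(C)c(=O)o2)[C@@]1(C)c3cc(OC)c(C)c(=O)o3 | intermediate (not isolated)
12 | lactol (hemiacetal carbon on C1, unassigned) | OC4[C@@H]1[C@H](CO4)[C@@](C)(c2cc(OC)c(C)c(=O)o2)[C@@]1(C)c3cc(OC)c(C)c(=O)o3 | intermediate (not isolated)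
13 | cis-fused γ-lactone (C1–C(=O)–O–CH2–C2; 3-oxabicyclo[3.2.0]heptan-2-one core, single enantiomer) | O=C4[C@@H]1[C@H](CO4)[C@@](C)(c2cc(OC)c(C)c(=O)o2)[C@@]1(C)c3cc(OC)c(C)c(=O)o3 | intermediate
14 | potassium hydroxy carboxylate (CO2K on C1, CH2OH on C2) | [K+].[O-]C(=O)[C@@H]1[C@H](CO)[C@@](C)(c2cc(OC)c(C)c(=O)o2)[C@@]1(C)c3cc(OC)c(C)c(=O)o3 | intermediate (not isolated)
15 | hydroxy methyl ester (CO2Me on C1, CH2OH on C2) | COC(=O)[C@@H]1[C@H](CO)[C@@](C)(c2cc(OC)c(C)c(=O)o2)[C@@]1(C)c3cc(OC)c(C)c(=O)o3 | intermediate
16 | (1S,2R,3S,4R)-2-(methoxycarbonyl)-3,4-bis(4-methoxy-3-methyl-2-oxo-2H-pyran-6-yl)-3,4-dimethylcyclobutane-1-carboxylic acid (CNP0481603.1) | COC(=O)[C@@H]1[C@H](C(=O)O)[C@@](C)(c2cc(OC)c(C)c(=O)o2)[C@@]1(C)c1cc(OC)c(C)c(=O)o1 | target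

**Count**

Total steps: 9. Longest linear sequence: 9 steps (1 or 2 to 16).

**Steps most likely to fail**

Step 7. The dehydrogenase may fail to bind or turn over a diol flanked by two quaternary carbons, or may discriminate poorly, or in the opposite sense, between the two CH2OH groups. The fallback sets out from 10 and returns at 16, replacing steps 7 to 9, by moving the desymmetrisation to the anhydride oxidation level. Swern oxidation of 10 ((COCl)2, DMSO, iPr2NEt, CH2Cl2, −78 °C; both alcohols are activated before base is added, so lactol formation is bypassed) should give meso dialdehyde F1. Pinnick oxidation (NaClO2, NaH2PO4, 2-methyl-2-butene, tBuOH/H2O) should then give meso diacid F2, and warming in Ac2O the meso cyclic anhydride F3. Cinchona-alkaloid-mediated methanolysis (MeOH, toluene, −50 °C) with whichever of the pseudoenantiomers quinidine and quinine directs methanol to the C1 carbonyl would give 16 directly; because both alkaloids are available, either enantiotopic carbonyl can be addressed.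

Step 3. Attack at ester carbonyls on quaternary carbons may be slow, and after the first acylation the new diketonate may add to the neighbouring cis ester in a Dieckmann-type five-ring closure. The fallback sets out from 5 and returns at 7 by changing the electrophile to the aldehyde oxidation level. LiAlH4 (THF, 0 °C to rt) should reduce 5 to acetonide-protected 3,4-bis(hydroxymethyl) compound F4. Swern oxidation should give dialdehyde F5, which cannot epimerise because both α-carbons are quaternary. Aldol addition of the dianion of 6 (LiN(iPr)2, THF, −78 °C, excess) should give bis(δ-hydroxy β-keto ester) F6 as a mixture of diastereomers. Dess–Martin oxidation (CH2Cl2, NaHCO3) would then converge on 7.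

Step 8. The hydroxy ester may re-close to the lactone during methylation, isolation or the following oxidation. The fallback sets out from 13 and returns at 16 by protecting the alcohol before the ester is made. After KOH opening to 14 as above, TBSCl/imidazole (DMF) should give silyl ester silyl ether F7. K2CO3 in MeOH/H2O cleaves only the silyl ester and should give silyloxy acid F8, which cannot lactonise. MeI/K2CO3 (DMF) should then give silyloxy methyl ester F9. Jones reagent (CrO3, H2SO4, acetone, 0 °C) would remove the silyl ether and oxidise the liberated alcohol in the same flask to give 16.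

**Further compounds**

F1 | step 7 | meso dialdehyde (CHO on C1 and C2) | O=C[C@@H]1[C@H](C=O)[C@@](C)(c2cc(OC)c(C)c(=O)o2)[C@@]1(C)c3cc(OC)c(C)c(=O)o3
F2 | step 7 | meso diacid (CO2H on C1 and C2) | OC(=O)[C@@H]1[C@H](C(=O)O)[C@@](C)(c2cc(OC)c(C)c(=O)o2)[C@@]1(C)c3cc(OC)c(C)c(=O)o3
F3 | step 7 | meso cyclic anhydride (C1–C(=O)–O–C(=O)–C2) | O=C4[C@@H]1[C@H](C(=O)O4)[C@@](C)(c2cc(OC)c(C)c(=O)o2)[C@@]1(C)c3cc(OC)c(C)c(=O)o3
F4 | step 3 | acetonide-protected meso 3,4-bis(hydroxymethyl)-3,4-dimethylcyclobutane | CC1(C)OC[C@@H]2[C@H](CO1)[C@@](C)(CO)[C@@]2(C)CO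
F5 | step 3 | acetonide-protected meso 3,4-dimethylcyclobutane-3,4-dicarbaldehyde | CC1(C)OC[C@@H]2[C@H](CO1)[C@@](C)(C=O)[C@@]2(C)C=O
F6 | step 3 | bis(δ-hydroxy β-keto ester) (C3, C4: CH3 and CH(OH)CH2C(=O)CH(CH3)CO2Et; side-chain centres unassigned) | CC1(C)OC[C@@H]2[C@H](CO1)[C@@](C)(C(O)CC(=O)C(C)C(=O)OCC)[C@@]2(C)C(O)CC(=O)C(C)C(=O)OCC
F7 | step 8 | tert-butyldimethylsilyl ester (C1) tert-butyldimethylsilyl ether (C2 CH2O) | CC(C)(C)[Si](C)(C)OC(=O)[C@@H]1[C@H](CO[Si](C)(C)C(C)(C)C)[C@@](C)(c2cc(OC)c(C)c(=O)o2)[C@@]1(C)c3cc(OC)c(C)c(=O)o3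
F8 | step 8 | silyloxy acid (CO2H on C1, CH2OTBS on C2) | OC(=O)[C@@H]1[C@H](CO[Si](C)(C)C(C)(C)C)[C@@](C)(c2cc(OC)c(C)c(=O)o2)[C@@]1(C)c3cc(OC)c(C)c(=O)o3
F9 | step 8 | silyloxy methyl ester (CO2Me on C1, CH2OTBS on C2) | COC(=O)[C@@H]1[C@H](CO[Si](C)(C)C(C)(C)C)[C@@](C)(c2cc(OC)c(C)c(=O)o2)[C@@]1(C)c3cc(OC)c(C)c(=O)o3
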